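Remark on the chemistry (one assumption): the hand of the ProPhenol ligand in step 1 and of the dirhodium carboxylate in step 15 is written as the usual models predict for the configurations drawn. If a first run shows the opposite sense, the antipodal ligand is used and nothing else changes.

Locants: ring system 1 is O1, C2, C3, C3a, C4–C7, C7a (the dihydrobenzofuran with the styryl group). Ring system 2 has primed locants. Its benzo ring (C3a', C4'–C7', C7a') is called the hub; C6' is bonded to C3.

## Analysis of the target

Compound 36 is a stilbene trimer built from two 2,3-diaryl-2,3-dihydrobenzofurans. Ring system 1 carries a 4-hydroxyphenyl group at C2, a hydroxyl at C4 and the (E)-4-hydroxystyryl group at C6. Its C3 is bonded to C6' of ring system 2, so the hub is at once the benzo ring of ring system 2 and the C3 aryl group of ring system 1. Ring system 2 carries a 2,4-dihydroxyphenyl group at C2', a 3,5-dihydroxyphenyl group at C3' and a hydroxyl at C4'. All four stereocentres are S, with C2/C3 trans and C2'/C3' trans. The two pairs are separated by the flat hub, so neither can steer the other and each needs its own source of absolute configuration. The sensitive groups are the eight phenols, the electron-rich (E)-stilbene, the benzylic aryl ethers O1–C2 and O1'–C2' (which ionise in acid, C2' more easily), and the diarylmethine hydrogens at C3 and C3' (whose removal by base opens the furan rings). The difficulty is the substitution pattern: in both benzo rings the carbon bearing the benzylic centre (C3a, C3a') lies between two oxygens with a carbon substituent para to it, which electrophilic substitution of a resorcinol does not give. The strategy rests on C3a of ring system 1, flanked by the oxygen-bearing C4 and C7a with the styryl-bearing C6 para: this ring is what a 3-styryl vinylketene (C4 to C7) and an ynol ether (C3a, C7a) that already carries C3 and C2 give on combination.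

## Retrosynthetic reasoning

36 to 35. The eight aryl O–CH3 bonds are cut first. Methyl is the one phenol protection that outlasts organolithiums, a ketene at 110 °C and a metal carbene, and one closing operation is cheaper than several orthogonal ones. The forward step must cleave eight ethers without leaving O1–C2 or O1'–C2' open.

35 to 34. C2' is the one centre allowed to arrive wrong, so 35 is traced to its C2' epimer 34. The bond O1'–C2' can open and re-form through a cation stabilised by the 2,4-dimethoxyphenyl group, and trans is the stable arrangement. This frees the ring-forming step from having to give trans directly.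

34 to 31 (through 33 and 32). The bond C2'–C3' is cut. C3' becomes a carbene carbon (diazo compound 33, from hydrazone 32 of ketone 31) and C2' the benzylic CH2 of an aryl ether. Cutting here, not at O1'–C2', means that C3', which no existing centre can control across the hub, is made in a step governed by a chiral catalyst. The forward reaction must insert into the benzylic C–H bond, not into the neighbouring methoxy group, and with high face selectivity.

31 to 29 and 30, then 29 to 28. The O1'–CH2 bond is cut to phenol 29 and alcohol 30, which brings in C2' with its aryl group as one commercial piece. Phenol 29 comes from ketone 28 by loss of one O-methyl group. The two methoxy groups ortho to the carbonyl are homotopic, so either gives 29, and the carbonyl group selects them among eight methyl ethers.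

28 to 25 and 26. The bond C3a'–C3' is cut to aryllithium 27 and acid chloride 26. Aryllithium 27 is drawn from bromide 25, not from a C–H bond: a base able to metalate between the methoxy groups could also remove the hydrogen at C3 or C2 and open ring system 1, whereas bromine–lithium exchange at −78 °C is faster than both. The price is a bromine atom carried as a spectator from 1 onward.

25 to 23 to 22. O-Methyl is exchanged for O-silyl (23), and in 23 the bond O1–C2 is cut to phenol 22. C2 bears a 4-methoxyphenyl group, so the bond forms by capture of a benzylic cation, and C2 is then dictated by C3 (trans). Only C3 has to arrive enantiopure, and the resorcinol ring is symmetric, so either oxygen can close.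

22 to 12 and 17. Three bonds of the benzo ring are cut at once: C3a–C4, C7–C7a and C4–C5. This gives siloxyalkyne 12 (C3a and C7a, with C3 and C2 attached) and cyclobutenone 17 (C4 to C7 with the styryl group). The cut solves the substitution problem by construction, since the alkyne carbon bearing the side chain must end between the two oxygens. The forward cascade must join that carbon to the ketene carbonyl carbon and leave the propargylic centre alone.

17 to 13 and 14. The styryl–ring bond is cut to vinyl bromide 13 (as styryllithium 15) and vinylogous ester 14, the usual one-flask entry to 3-substituted cyclobutenones.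

12 to 9 to 8. The O–C(sp) bond is cut: the oxygen is placed on terminal alkyne 9 by oxidation of its acetylide 10 to ynolate 11. This avoids strong base next to an enolisable centre, which an ester homologation would need. Alkyne 9 is the silyl ether of 8.

8 to 5 and 6. The bond C2–C3 is cut to aldehyde 6 and allenylindium 7, made from mesylate 5. The cut places the transferable chirality on C3, the only centre of this fragment that survives to the target.

5 to 4 to 3 to 1 and 2. The mesylate comes from propargylic alcohol 4, and its C–C bond to the alkyne is cut to aldehyde 1 and silylacetylene 2. An asymmetric alkynylation is the single source of chirality for ring system 1.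

## Alternatives that were turned down

Alternative 1: Disconnection: C3–C3a of ring system 1 is traced to the C4–C4a bond of a flavanone, so the five-membered ring comes from contraction of the pyranone of A1, (2S)-7-benzyloxy-5-methoxy-2-(4-methoxyphenyl)chroman-4-one. Forward key step: PhI(OAc)2 and H2SO4 in trimethyl orthoformate give an alpha-iodanyl ketal; the aryl carbon C4a shifts to C3 with loss of iodobenzene, and the old carbonyl carbon ends as the ester of A2, methyl (2S,3S)-6-benzyloxy-4-methoxy-2-(4-methoxyphenyl)-2,3-dihydrobenzofuran-3-carboxylate.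
- For it: an inexpensive flavonoid skeleton supplies O1, C2 with its aryl group, the C4 oxygen and the benzo ring in one piece; the contraction is one step; trans follows from the epimerisable ester.
- Against it for this target: A2 has oxygen at C6 where the target has the styryl carbon, and an ester at C3 where the target has the whole hub. C6 needs debenzylation, triflation and coupling. The hub and ring system 2 would have to be grown from a carboxyl carbon over many steps in which C3 is alpha to a carbonyl group and beta to O1, open to epimerisation and ring-opening elimination. The C2 centre of a flavanone is itself labile in acid (ring–chain equilibrium with the chalcone), so the enantiopurity of A2 is not secured.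
- Comparison: on cost and on how fast a trans dihydrobenzofuran is reached, Alternative 1 is stronger. The chosen strategy offers instead a ring-forming step that puts the styryl group on C6 and the aryl group on C3 at once, and a C3 centre that is never next to a carbonyl group.

Alternative 2: Disconnection: C2'–C3' and O1'–C2' of ring system 2, a [4+1] annulation. Forward key step: Cs2CO3 eliminates sulfinate from sulfone A3, 5-bromo-2-[(3,5-dimethoxyphenyl)(4-methylphenylsulfonyl)methyl]-3-methoxyphenol, to give an ortho-quinone methide, and deprotonates sulfonium salt A4, trans-1-(2,4-dimethoxybenzyl)-2,5-dimethylthiolan-1-ium tetrafluoroborate (enantiomer as required for A5). Conjugate addition of the ylide and displacement of the thiolane by the phenoxide give A5, (2S,3S)-6-bromo-2-(2,4-dimethoxyphenyl)-3-(3,5-dimethoxyphenyl)-4-methoxy-2,3-dihydrobenzofuran.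
- For it: two bonds and both centres in one basic step, trans directly, no acid near the labile C2' ether, and a bromide left for joining. For ring system 2 this is shorter than steps 13 to 16 of the chosen route, and on that point it is the stronger plan.
- Against it: the centre that survives later acid is C3'. It forms at the prochiral methide carbon, one bond further from the sulfur auxiliary than C2'. Its configuration depends on the face selectivity of a semi-stabilised benzylic ylide toward a hindered quinone methide and on whether betaine formation is reversible, which is harder to argue than a catalyst-bound carbene. As an overall strategy it also leaves the harder half open: from A5 the centre C3 must be created at a bromide, and the 2,5-disubstituted resorcinol of ring system 1 must still be assembled around it.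
- Comparison: the chosen strategy spends its key step on that ring and brings C3 in finished. The annulation of Alternative 2 is kept as the reserve for step 15.

Alternative 3: Disconnection: the hub ring is cut at C6'–C7' (and back through dehydration and enolisation) to a triketone chain on C3, A6, 1-[(2S,3S)-6-bromo-4-methoxy-2-(4-methoxyphenyl)-2,3-dihydrobenzofuran-3-yl]hexane-1,3,5-trione. Forward key step: aqueous KOH; the terminal methyl carbon attacks the ketone carbon on C3 (aldol), and loss of water and enolisation give resorcinol A7, 5-[(2S,3S)-6-bromo-4-methoxy-2-(4-methoxyphenyl)-2,3-dihydrobenzofuran-3-yl]benzene-1,3-diol.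
- For it: cheap and metal-free, and the hub arrives with two free hydroxyls while all other oxygens are methylated. The chosen route needs a separate demethylation (step 12) for that differentiation, so here Alternative 3 is stronger.
- Against it: in A6, C3 is alpha to a ketone and beta to the aryloxy oxygen O1. Hydroxide can enolise toward C3 and expel the phenoxide; reclosure by oxa-Michael addition restores trans but not the absolute configuration. The triketone can also close through oxygen to a pyranone. Afterwards the carbon between the two hub hydroxyls must still be bonded to C3', where electrophiles do not attack a resorcinol, and ring system 1 with its styryl group is presupposed.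
- Comparison: the chosen strategy has a less well differentiated hub, but it never exposes C3 to enolising base and it builds the benzo ring that Alternative 3 takes for granted.

Key step: step 8

## Route

Step 1
Reactants: 1 4-bromo-3,5-dimethoxybenzaldehyde; 2 ethynyltrimethylsilane
Product: 3 (R)-1-(4-bromo-3,5-dimethoxyphenyl)-3-(trimethylsilyl)prop-2-yn-1-ol
Conditions: Me2Zn (3 equiv), (S,S)-ProPhenol (10 mol%), Ph3P=O (20 mol%), toluene, 0 °C
Reagents that add atoms: none
Why: Zinc–ProPhenol catalysed asymmetric alkynylation of an aromatic aldehyde; the dinuclear zinc complex binds the aldehyde and the alkynylzinc and delivers the alkynyl group to the Si face, which sets the carbinol centre (R by the sequence rule, because the silylalkynyl group outranks the aryl group).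

Step 2
Reactants: 3 silylated propargylic alcohol
Product: 4 (S)-1-(4-bromo-3,5-dimethoxyphenyl)prop-2-yn-1-ol
Conditions: K2CO3 (cat.), MeOH, rt
Reagents that add atoms: none
Why: Methoxide-induced protodesilylation of the alkynylsilane; the carbinol centre is untouched and only its descriptor changes, since ethynyl ranks below aryl.

Step 3
Reactants: 4 propargylic alcohol
Product: 5 (S)-1-(4-bromo-3,5-dimethoxyphenyl)prop-2-yn-1-yl methanesulfonate
Conditions: MsCl, Et3N, CH2Cl2, −78 °C; used crude
Reagents that add atoms: methanesulfonyl chloride, CS(=O)(=O)Cl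
Why: O-Sulfonylation with retention; the meta methoxy groups and the bromine do not stabilise a benzylic cation, so the mesylate should last at low temperature long enough to be used at once.

Step 4
Reactants: 5 propargylic mesylate; 6 4-methoxybenzaldehyde
Product: 8 (1S,2R)-2-(4-bromo-3,5-dimethoxyphenyl)-1-(4-methoxyphenyl)but-3-yn-1-ol, via allenylindium 7 (not isolated)
Conditions: Pd(dppf)Cl2 (5 mol%), InI (1.4 equiv), THF–HMPA 3:1, 0 °C → rt
Reagents that add atoms: none
Why: Marshall propargylation: zerovalent palladium displaces the mesylate anti (SN2'), oxidative transmetalation with InI gives the allenylindium 7 with retention, and 7 adds to the aldehyde through a closed SE2' transition state, so the new C2–C3 bond replaces the C–O bond with overall inversion and the aldehyde substituent takes the anti position. The centre that matters is C3; any syn isomer differs only at C2, which is erased in step 9, and can be carried along.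

Step 5
Reactants: 8 anti homopropargylic alcohol
Product: 9 tert-butyl{[(1S,2R)-2-(4-bromo-3,5-dimethoxyphenyl)-1-(4-methoxyphenyl)but-3-yn-1-yl]oxy}dimethylsilane
Conditions: t-BuMe2SiOTf, 2,6-lutidine, CH2Cl2, −78 → 0 °C
Reagents that add atoms: tert-butyldimethylsilyl trifluoromethanesulfonate, CC(C)(C)[Si](C)(C)OS(=O)(=O)C(F)(F)F
Why: Silylation of the secondary alcohol, so that the alkyne C–H is the only acidic site in step 6.

Step 6
Reactants: 9 silyl-protected alkyne
Product: 12 {[(3S,4S)-3-(4-bromo-3,5-dimethoxyphenyl)-4-[(tert-butyldimethylsilyl)oxy]-4-(4-methoxyphenyl)but-1-yn-1-yl]oxy}tri(propan-2-yl)silane, via lithium acetylide 10 (not isolated), via lithium ynolate 11 (not isolated)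
Conditions: LiN(SiMe3)2 (2.2 equiv), THF, −78 °C; t-BuOOH (1.0 equiv), −78 → 0 °C; i-Pr3SiOTf, −78 °C → rt
Reagents that add atoms: tert-butyl hydroperoxide, CC(C)(C)OO; triisopropylsilyl trifluoromethanesulfonate, CC(C)[Si](C(C)C)(C(C)C)OS(=O)(=O)C(F)(F)F
Why: Julia oxidation of a lithium acetylide by lithium tert-butyl peroxide to the ynolate, then O-silylation by the bulky silyl triflate. LiN(SiMe3)2 neither exchanges the aryl bromide nor removes the propargylic hydrogen, so C3 is safe (its descriptor becomes S because the oxygenated alkynyl group now outranks aryl).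

Step 7
Reactants: 13 (E)-1-(2-bromovinyl)-4-methoxybenzene; 14 3-ethoxycyclobut-2-en-1-one
Product: 17 3-[(E)-2-(4-methoxyphenyl)ethenyl]cyclobut-2-en-1-one, via styryllithium 15 (not isolated), via lithium alkoxide 16 (not isolated)
Conditions: t-BuLi (2.0 equiv), Et2O, −78 °C; 14, −78 °C; 1 M HCl, 0 °C
Reagents that add atoms: water, O
Why: Bromine–lithium exchange with retention of alkene geometry, 1,2-addition to the vinylogous ester, and acid hydrolysis of the enol ether with loss of the tertiary hydroxyl (Stork–Danheiser carbonyl transposition), the standard entry to 3-substituted cyclobutenones.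

Step 8
Reactants: 12 siloxyalkyne; 17 styrylcyclobutenone
Product: 22 2-[(1S,2S)-1-(4-bromo-3,5-dimethoxyphenyl)-2-[(tert-butyldimethylsilyl)oxy]-2-(4-methoxyphenyl)ethyl]-5-[(E)-2-(4-methoxyphenyl)ethenyl]-3-[(triisopropylsilyl)oxy]phenol, via vinylketene 18 (not isolated), via cyclobutenone adduct 19 (not isolated), via dienylketene 20 (not isolated), via cyclohexadienone 21 (not isolated)
Conditions: 17 (1.3 equiv, added in portions), toluene, 80 °C, then 110 °C
Reagents that add atoms: none
Why: Danheiser benzannulation of a cyclobutenone with a siloxyalkyne. At 80 °C 17 opens in a four-electron electrocyclic reaction to vinylketene 18; the alkyne carbon beta to oxygen, which carries the side chain and is the nucleophilic end of the ynol ether, bonds to the ketene carbonyl carbon and the oxygen-bearing carbon to the ketene alpha carbon in a [2+2] cycloaddition that gives 19. Four-electron opening of 19 gives dienylketene 20, whose six-electron disrotatory electrocyclisation closes the six-membered ring as 21, and tautomerisation gives the phenol; the bonds made are C3a–C4, C7–C7a and C4–C5. The benzene ring is thus closed by electrocyclisation, and the only other ring, the four-membered ring of 19, is formed and opened again. No stereocentre is created: the sp3 ring carbon of 19 is lost on ring opening, and C3 and C2 are spectators because no acid, base or ionising medium is present. The one selectivity needed is the regiochemistry of the [2+2] step, and the polarity of the ynol ether against the ketene fixes it so that the side chain ends between the two oxygens and the styryl group para to it. The cross reaction must also outrun self-condensation of 18, which portionwise addition of 17 to the alkyne favours; the free phenol of 22 is flanked by the bulky side chain and should resist acylation by 18.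

Step 9
Reactants: 22 resorcinol monosilyl ether
Product: 23 (2S,3S)-3-(4-bromo-3,5-dimethoxyphenyl)-2-(4-methoxyphenyl)-6-[(E)-2-(4-methoxyphenyl)ethenyl]-4-[(triisopropylsilyl)oxy]-2,3-dihydrobenzofuran
Conditions: CF3CO2H (2 equiv), CH2Cl2, 0 °C
Reagents that add atoms: none
Why: SN1 cycloetherification: the 4-methoxybenzylic silyl ether ionises, the neighbouring free phenol captures the cation in a five-membered ring, and reversible ionisation of the product leads to the more stable trans isomer, so C2 is set by C3 whatever its configuration in 22. Capture by the adjacent oxygen should outrun loss of the C3 proton from the cation, and the aryl silyl ether survives.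

Step 10
Reactants: 23 silyl-protected dihydrobenzofuran
Product: 25 (2S,3S)-3-(4-bromo-3,5-dimethoxyphenyl)-4-methoxy-2-(4-methoxyphenyl)-6-[(E)-2-(4-methoxyphenyl)ethenyl]-2,3-dihydrobenzofuran, via ammonium phenoxide 24 (not isolated)
Conditions: Bu4NF, MeI, THF, 0 °C → rt
Reagents that add atoms: iodomethane, CI
Why: Fluoride cleaves the aryl silyl ether and the tetrabutylammonium phenoxide is methylated in the same flask (Williamson ether synthesis).

Step 11
Reactants: 25 hub bromide; 26 3,5-dimethoxybenzoyl chloride
Product: 28 {2,6-dimethoxy-4-[(2S,3S)-4-methoxy-2-(4-methoxyphenyl)-6-[(E)-2-(4-methoxyphenyl)ethenyl]-2,3-dihydrobenzofuran-3-yl]phenyl}(3,5-dimethoxyphenyl)methanone, via aryllithium 27 (not isolated)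
Conditions: n-BuLi (1.05 equiv), THF, −78 °C; 26, −78 → 0 °C
Reagents that add atoms: none
Why: Bromine–lithium exchange at −78 °C is faster than deprotonation at C2 or C3, and the 2,6-dimethoxyaryllithium is acylated by the acid chloride; the doubly ortho-substituted ketone is too hindered for a second addition.

Step 12
Reactants: 28 hub diaryl ketone
Product: 29 {2-hydroxy-6-methoxy-4-[(2S,3S)-4-methoxy-2-(4-methoxyphenyl)-6-[(E)-2-(4-methoxyphenyl)ethenyl]-2,3-dihydrobenzofuran-3-yl]phenyl}(3,5-dimethoxyphenyl)methanone
Conditions: BCl3 (1.2 equiv), CH2Cl2, −78 → 0 °C; aq. NaHCO3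
Reagents that add atoms: none
Why: Chelation-controlled demethylation: boron bound to the ketone oxygen cleaves only a methoxy group ortho to the carbonyl, and the first cleavage ties the boron up in a six-membered chelate, so the reaction stops at one. The two ortho methoxy groups are homotopic, so either gives 29.

Step 13
Reactants: 29 ortho-hydroxy ketone; 30 (2,4-dimethoxyphenyl)methanol
Product: 31 {2-[(2,4-dimethoxybenzyl)oxy]-6-methoxy-4-[(2S,3S)-4-methoxy-2-(4-methoxyphenyl)-6-[(E)-2-(4-methoxyphenyl)ethenyl]-2,3-dihydrobenzofuran-3-yl]phenyl}(3,5-dimethoxyphenyl)methanone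
Conditions: PPh3, DIAD, THF, 0 °C → rt
Reagents that add atoms: none
Why: Mitsunobu etherification of the acidic, hydrogen-bonded phenol with an activated benzylic alcohol; it puts C2' and its aryl group on O1' under neutral conditions.

Step 14
Reactants: 31 benzyl ether ketone
Product: 32 hydrazone of 31: {2-[(2,4-dimethoxybenzyl)oxy]-6-methoxy-4-[(2S,3S)-4-methoxy-2-(4-methoxyphenyl)-6-[(E)-2-(4-methoxyphenyl)ethenyl]-2,3-dihydrobenzofuran-3-yl]phenyl}(3,5-dimethoxyphenyl)methanone hydrazone
Conditions: N2H4 (anhydrous, 10 equiv), AcOH (cat.), EtOH, 80 °C, sealed tube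
Reagents that add atoms: hydrazine, NN
Why: Acid-catalysed condensation of a diaryl ketone with hydrazine; forcing conditions are chosen because the carbonyl group has two ortho substituents.

Step 15
Reactants: 32 hydrazone
Product: 34 (2S,3S)-3-[(2R,3S)-2-(2,4-dimethoxyphenyl)-3-(3,5-dimethoxyphenyl)-4-methoxy-2,3-dihydrobenzofuran-6-yl]-4-methoxy-2-(4-methoxyphenyl)-6-[(E)-2-(4-methoxyphenyl)ethenyl]-2,3-dihydrobenzofuran, via diazo compound 33 (not isolated)
Conditions: MnO2, CH2Cl2, 0 °C; filter; Rh2(S-PTAD)4 (1 mol%), CH2Cl2, 0 °C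
Reagents that add atoms: none
Why: Oxidation of the hydrazone to the diaryldiazomethane and dirhodium-catalysed intramolecular C–H insertion of the donor/donor carbene into the 2,4-dimethoxybenzylic C–H bond (hydride shift to the carbene carbon, then C–C bond formation inside the chiral carboxylate pocket); this closes the five-membered ring, sets C3' under catalyst control and gives the cis isomer kinetically. The doubly activated benzylic C–H bond should be taken in preference to the C–H bonds of the neighbouring methoxy group, which is the site selectivity the step needs.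

Step 16
Reactants: 34 cis isomer at ring system 2
Product: 35 (2S,3S)-3-[(2S,3S)-2-(2,4-dimethoxyphenyl)-3-(3,5-dimethoxyphenyl)-4-methoxy-2,3-dihydrobenzofuran-6-yl]-4-methoxy-2-(4-methoxyphenyl)-6-[(E)-2-(4-methoxyphenyl)ethenyl]-2,3-dihydrobenzofuran
Conditions: CF3CO2H (0.2 equiv), CH2Cl2, 0 °C → rt
Reagents that add atoms: none
Why: Acid-mediated epimerisation at C2' by reversible opening of O1'–C2' to the 2,4-dimethoxybenzylic cation; trans is the thermodynamic isomer and C3' is not involved.

Step 17
Reactants: 35 octamethyl ether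
Product: 36 (2S,3S)-3-[(2S,3S)-2-(2,4-dihydroxyphenyl)-3-(3,5-dihydroxyphenyl)-4-hydroxy-2,3-dihydrobenzofuran-6-yl]-2-(4-hydroxyphenyl)-6-[(E)-2-(4-hydroxyphenyl)ethenyl]-2,3-dihydrobenzofuran-4-ol (CNP0118407.1)
Conditions: BBr3 (16 equiv), CH2Cl2, −78 → 0 °C; MeOH, then H2O
Reagents that add atoms: none
Why: Lewis-acid cleavage of the eight aryl methyl ethers (bromide attacks the O-methyl carbon of the boron-complexed ether, SN2); in this skeleton no nucleophilic ring lies within reach of the stilbene, and any opening at C2 or C2' recloses to the trans isomers.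

## Compound list

1 | 4-bromo-3,5-dimethoxybenzaldehyde | COc1cc(C=O)cc(OC)c1Br | starting material
2 | ethynyltrimethylsilane | C[Si](C)(C)C#C | starting material
3 | (R)-1-(4-bromo-3,5-dimethoxyphenyl)-3-(trimethylsilyl)prop-2-yn-1-ol | C[Si](C)(C)C#C[C@H](O)c1cc(OC)c(Br)c(OC)c1 | intermediate
4 | (S)-1-(4-bromo-3,5-dimethoxyphenyl)prop-2-yn-1-ol | C#C[C@H](O)c1cc(OC)c(Br)c(OC)c1 | intermediate
5 | (S)-1-(4-bromo-3,5-dimethoxyphenyl)prop-2-yn-1-yl methanesulfonate | C#C[C@H](OS(C)(=O)=O)c1cc(OC)c(Br)c(OC)c1 | intermediate
6 | 4-methoxybenzaldehyde | COc1ccc(C=O)cc1 | starting material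
7 | (aS)-[3-(4-bromo-3,5-dimethoxyphenyl)propa-1,2-dien-1-yl]indium iodide methanesulfonate | CS(=O)(=O)O[In](I)C([H])=[C@@]=C([H])c1cc(OC)c(Br)c(OC)c1 | intermediate
8 | (1S,2R)-2-(4-bromo-3,5-dimethoxyphenyl)-1-(4-methoxyphenyl)but-3-yn-1-ol | C#C[C@H](c1cc(OC)c(Br)c(OC)c1)[C@H](O)c1ccc(OC)cc1 | intermediate
9 | tert-butyl{[(1S,2R)-2-(4-bromo-3,5-dimethoxyphenyl)-1-(4-methoxyphenyl)but-3-yn-1-yl]oxy}dimethylsilane | C#C[C@H](c1cc(OC)c(Br)c(OC)c1)[C@H](O[Si](C)(C)C(C)(C)C)c1ccc(OC)cc1 | intermediate
10 | lithium acetylide of 9 | [Li]C#C[C@H](c1cc(OC)c(Br)c(OC)c1)[C@H](O[Si](C)(C)C(C)(C)C)c1ccc(OC)cc1 | intermediate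
11 | lithium (3S,4S)-3-(4-bromo-3,5-dimethoxyphenyl)-4-[(tert-butyldimethylsilyl)oxy]-4-(4-methoxyphenyl)but-1-yn-1-olate | [Li+].[O-]C#C[C@H](c1cc(OC)c(Br)c(OC)c1)[C@H](O[Si](C)(C)C(C)(C)C)c1ccc(OC)cc1 | intermediate
12 | {[(3S,4S)-3-(4-bromo-3,5-dimethoxyphenyl)-4-[(tert-butyldimethylsilyl)oxy]-4-(4-methoxyphenyl)but-1-yn-1-yl]oxy}tri(propan-2-yl)silane | CC(C)[Si](C(C)C)(C(C)C)OC#C[C@H](c1cc(OC)c(Br)c(OC)c1)[C@H](O[Si](C)(C)C(C)(C)C)c1ccc(OC)cc1 | intermediate
13 | (E)-1-(2-bromovinyl)-4-methoxybenzene | COc1ccc(/C=C/Br)cc1 | starting material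
14 | 3-ethoxycyclobut-2-en-1-one | CCOC1=CC(=O)C1 | starting material
15 | [(E)-2-(4-methoxyphenyl)ethenyl]lithium | COc1ccc(/C=C/[Li])cc1 | intermediate
16 | lithium 3-ethoxy-1-[(E)-2-(4-methoxyphenyl)ethenyl]cyclobut-2-en-1-olate | CCOC1=CC([O-])(/C=C/c2ccc(OC)cc2)C1.[Li+] | intermediate
17 | 3-[(E)-2-(4-methoxyphenyl)ethenyl]cyclobut-2-en-1-one | COc1ccc(/C=C/C2=CC(=O)C2)cc1 | intermediate
18 | (E)-5-(4-methoxyphenyl)-3-methylidenepenta-1,4-dien-1-one (vinylketene) | COc1ccc(/C=C/C(=C)C=C=O)cc1 | intermediate
19 | 2-[(1S,2S)-1-(4-bromo-3,5-dimethoxyphenyl)-2-[(tert-butyldimethylsilyl)oxy]-2-(4-methoxyphenyl)ethyl]-4-[(E)-4-(4-methoxyphenyl)buta-1,3-dien-2-yl]-3-[(triisopropylsilyl)oxy]cyclobut-2-en-1-one (both epimers at ring C4) | COc1ccc(/C=C/C(=C)C2C(=O)C([C@H](c3cc(OC)c(Br)c(OC)c3)[C@H](O[Si](C)(C)C(C)(C)C)c3ccc(OC)cc3)=C2O[Si](C(C)C)(C(C)C)C(C)C)cc1 | intermediate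
20 | dienylketene from 19: the ketene carbon bears the (1S,2S) side chain, the next carbon the silyloxy group, then CH= and the 2-substituted buta-1,3-diene, with ketene and diene cis on the enol ether double bond | COc1ccc(/C=C/C(=C)\C=C(O[Si](C(C)C)(C(C)C)C(C)C)/C(=C=O)[C@H](c2cc(OC)c(Br)c(OC)c2)[C@H](O[Si](C)(C)C(C)(C)C)c2ccc(OC)cc2)cc1 | intermediate
21 | 2-[(1S,2S)-1-(4-bromo-3,5-dimethoxyphenyl)-2-[(tert-butyldimethylsilyl)oxy]-2-(4-methoxyphenyl)ethyl]-5-[(E)-2-(4-methoxyphenyl)ethenyl]-3-[(triisopropylsilyl)oxy]cyclohexa-2,4-dien-1-one | COc1ccc(/C=C/C2=CC(O[Si](C(C)C)(C(C)C)C(C)C)=C([C@H](c3cc(OC)c(Br)c(OC)c3)[C@H](O[Si](C)(C)C(C)(C)C)c3ccc(OC)cc3)C(=O)C2)cc1 | intermediate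
22 | 2-[(1S,2S)-1-(4-bromo-3,5-dimethoxyphenyl)-2-[(tert-butyldimethylsilyl)oxy]-2-(4-methoxyphenyl)ethyl]-5-[(E)-2-(4-methoxyphenyl)ethenyl]-3-[(triisopropylsilyl)oxy]phenol | COc1ccc(/C=C/c2cc(O)c([C@H](c3cc(OC)c(Br)c(OC)c3)[C@H](O[Si](C)(C)C(C)(C)C)c3ccc(OC)cc3)c(O[Si](C(C)C)(C(C)C)C(C)C)c2)cc1 | intermediate
23 | (2S,3S)-3-(4-bromo-3,5-dimethoxyphenyl)-2-(4-methoxyphenyl)-6-[(E)-2-(4-methoxyphenyl)ethenyl]-4-[(triisopropylsilyl)oxy]-2,3-dihydrobenzofuran | COc1ccc(/C=C/c2cc(O[Si](C(C)C)(C(C)C)C(C)C)c3c(c2)O[C@H](c2ccc(OC)cc2)[C@H]3c2cc(OC)c(Br)c(OC)c2)cc1 | intermediate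
24 | tetrabutylammonium (2S,3S)-3-(4-bromo-3,5-dimethoxyphenyl)-2-(4-methoxyphenyl)-6-[(E)-2-(4-methoxyphenyl)ethenyl]-2,3-dihydrobenzofuran-4-olate | COc1ccc(/C=C/c2cc([O-])c3c(c2)O[C@H](c2ccc(OC)cc2)[C@H]3c2cc(OC)c(Br)c(OC)c2)cc1.CCCC[N+](CCCC)(CCCC)CCCC | intermediate
25 | (2S,3S)-3-(4-bromo-3,5-dimethoxyphenyl)-4-methoxy-2-(4-methoxyphenyl)-6-[(E)-2-(4-methoxyphenyl)ethenyl]-2,3-dihydrobenzofuran | COc1ccc(/C=C/c2cc(OC)c3c(c2)O[C@H](c2ccc(OC)cc2)[C@H]3c2cc(OC)c(Br)c(OC)c2)cc1 | intermediate
26 | 3,5-dimethoxybenzoyl chloride | COc1cc(cc(OC)c1)C(=O)Cl | starting material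
27 | {2,6-dimethoxy-4-[(2S,3S)-4-methoxy-2-(4-methoxyphenyl)-6-[(E)-2-(4-methoxyphenyl)ethenyl]-2,3-dihydrobenzofuran-3-yl]phenyl}lithium | COc1ccc(/C=C/c2cc(OC)c3c(c2)O[C@H](c2ccc(OC)cc2)[C@H]3c2cc(OC)c([Li])c(OC)c2)cc1 | intermediate
28 | {2,6-dimethoxy-4-[(2S,3S)-4-methoxy-2-(4-methoxyphenyl)-6-[(E)-2-(4-methoxyphenyl)ethenyl]-2,3-dihydrobenzofuran-3-yl]phenyl}(3,5-dimethoxyphenyl)methanone | COc1ccc(/C=C/c2cc(OC)c3c(c2)O[C@H](c2ccc(OC)cc2)[C@H]3c2cc(OC)c(C(=O)c4cc(OC)cc(OC)c4)c(OC)c2)cc1 | intermediate
29 | {2-hydroxy-6-methoxy-4-[(2S,3S)-4-methoxy-2-(4-methoxyphenyl)-6-[(E)-2-(4-methoxyphenyl)ethenyl]-2,3-dihydrobenzofuran-3-yl]phenyl}(3,5-dimethoxyphenyl)methanone | COc1ccc(/C=C/c2cc(OC)c3c(c2)O[C@H](c2ccc(OC)cc2)[C@H]3c2cc(O)c(C(=O)c4cc(OC)cc(OC)c4)c(OC)c2)cc1 | intermediate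
30 | (2,4-dimethoxyphenyl)methanol | COc1ccc(CO)c(OC)c1 | starting material
31 | {2-[(2,4-dimethoxybenzyl)oxy]-6-methoxy-4-[(2S,3S)-4-methoxy-2-(4-methoxyphenyl)-6-[(E)-2-(4-methoxyphenyl)ethenyl]-2,3-dihydrobenzofuran-3-yl]phenyl}(3,5-dimethoxyphenyl)methanone | COc1ccc(/C=C/c2cc(OC)c3c(c2)O[C@H](c2ccc(OC)cc2)[C@H]3c2cc(OCc4ccc(OC)cc4OC)c(C(=O)c4cc(OC)cc(OC)c4)c(OC)c2)cc1 | intermediate
32 | hydrazone of 31 (C=N–NH2 in place of C=O) | COc1ccc(/C=C/c2cc(OC)c3c(c2)O[C@H](c2ccc(OC)cc2)[C@H]3c2cc(OCc4ccc(OC)cc4OC)c(C(=NN)c4cc(OC)cc(OC)c4)c(OC)c2)cc1 | intermediate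
33 | diazo compound from 32 (C=N2 in place of C=O of 31) | COc1ccc(/C=C/c2cc(OC)c3c(c2)O[C@H](c2ccc(OC)cc2)[C@H]3c2cc(OCc4ccc(OC)cc4OC)c(C(=[N+]=[N-])c4cc(OC)cc(OC)c4)c(OC)c2)cc1 | intermediate
34 | (2S,3S)-3-[(2R,3S)-2-(2,4-dimethoxyphenyl)-3-(3,5-dimethoxyphenyl)-4-methoxy-2,3-dihydrobenzofuran-6-yl]-4-methoxy-2-(4-methoxyphenyl)-6-[(E)-2-(4-methoxyphenyl)ethenyl]-2,3-dihydrobenzofuran | COc1ccc(/C=C/c2cc(OC)c3c(c2)O[C@H](c2ccc(OC)cc2)[C@H]3c2cc(OC)c3c(c2)O[C@@H](c2ccc(OC)cc2OC)[C@H]3c2cc(OC)cc(OC)c2)cc1 | intermediate
35 | (2S,3S)-3-[(2S,3S)-2-(2,4-dimethoxyphenyl)-3-(3,5-dimethoxyphenyl)-4-methoxy-2,3-dihydrobenzofuran-6-yl]-4-methoxy-2-(4-methoxyphenyl)-6-[(E)-2-(4-methoxyphenyl)ethenyl]-2,3-dihydrobenzofuran | COc1ccc(/C=C/c2cc(OC)c3c(c2)O[C@H](c2ccc(OC)cc2)[C@H]3c2cc(OC)c3c(c2)O[C@H](c2ccc(OC)cc2OC)[C@H]3c2cc(OC)cc(OC)c2)cc1 | intermediate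
36 | (2S,3S)-3-[(2S,3S)-2-(2,4-dihydroxyphenyl)-3-(3,5-dihydroxyphenyl)-4-hydroxy-2,3-dihydrobenzofuran-6-yl]-2-(4-hydroxyphenyl)-6-[(E)-2-(4-hydroxyphenyl)ethenyl]-2,3-dihydrobenzofuran-4-ol | Oc1ccc(/C=C/c2cc(O)c3c(c2)O[C@H](c2ccc(O)cc2)[C@H]3c2cc(O)c3c(c2)O[C@H](c2ccc(O)cc2O)[C@H]3c2cc(O)cc(O)c2)cc1 | target

## Step count and least certain steps

Total: 17 steps. Longest linear sequence: 16 steps (1 to 6, then 8 to 17); step 7 is a one-step branch.

Step 8 (key step). The most likely failure is that the [2+2] step is slowed by the doubly branched substituent on the nucleophilic alkyne carbon, so that self-condensation of vinylketene 18, or thermal decay of 12 at the temperature needed to open 17, takes over. The fallback makes the same ketene at room temperature by a different reaction, 1,4-dehydrochlorination of a dienoyl chloride, which separates ketene generation from the electrocyclic steps. It sets out from 6: Horner–Wadsworth–Emmons reaction with triethyl 3-methyl-4-phosphonocrotonate (NaH, THF) gives ethyl (2E,4E)-5-(4-methoxyphenyl)-3-methylpenta-2,4-dienoate F1, LiOH gives the dienoic acid F2, and oxalyl chloride gives the dienoyl chloride F3. F3 is added by syringe pump to 12 and Et3N in toluene at 20 °C, which should give 19 by way of 18; the solution is then heated to 110 °C and the fallback rejoins the route at 22.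

Step 4. The risk is partial racemisation at C3, either by ionisation of the benzylic mesylate 5 before palladium attacks or by propargyl–allenyl metallotropy in 7, which an aryl group makes easier than an alkyl group; poor anti selectivity would not matter. The fallback uses a covalent, configurationally stable allenylboronate. From 4, methyl chloroformate and pyridine give methyl (S)-1-(4-bromo-3,5-dimethoxyphenyl)prop-2-yn-1-yl carbonate F4. Copper-catalysed anti-SN2' borylation (CuOt-Bu, Xantphos, B2pin2, THF) gives the allenylboronate 2-[(aS)-3-(4-bromo-3,5-dimethoxyphenyl)propa-1,2-dien-1-yl]-4,4,5,5-tetramethyl-1,3,2-dioxaborolane F5, which is isolated and added to 6 (toluene, 60 °C) through the same closed six-membered transition state; it returns at 8.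

Step 14. The risk is incomplete condensation, because the carbonyl carbon of 31 is shielded by two ortho alkoxy groups, and loss of the acid-labile benzyl ether on long heating. The fallback thionates first: from 31, Lawesson's reagent (toluene, 80 °C) gives the thioketone F6 (C=S in place of C=O of 31), whose thiocarbonyl group reacts with hydrazine at room temperature; it returns at 32.

Step 15. The risk is low enantioselectivity at C3', because the carbene aryl group has two ortho substituents, a case at the edge of the usual substrates, and competing insertion into the methoxy C–H bonds. The fallback is a [4+1] annulation of an ortho-quinone methide with a sulfur ylide, which needs neither step 13 nor step 14. From 29, NaBH4 gives the diarylmethanol F7, and 4-methylbenzenesulfinic acid (CH2Cl2, rt) gives the sulfone F8. Separately, 30, trans-2,5-dimethylthiolane and HBF4·OEt2 give the sulfonium salt trans-1-(2,4-dimethoxybenzyl)-2,5-dimethylthiolan-1-ium tetrafluoroborate F9. Cs2CO3 in CH2Cl2 releases the quinone methide from F8 and the ylide from F9; conjugate addition forms C2'–C3' and the phenoxide displaces the thiolane, which should give the trans compound directly, so the fallback returns at 35. The thiolane enantiomer that gives 35 is used; if induction is incomplete, the two diastereomers, which differ in ring system 2 only, are separated.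

Step 17. The risk is ionisation of O1'–C2' (and O1–C2) by the Lewis acid followed by Friedel–Crafts alkylation of an electron-rich ring instead of reclosure, together with incomplete cleavage of eight ethers. The fallback is dealkylation by a soft nucleophile under basic conditions, where no benzylic cation can form: from 35, NaSEt (excess) in DMF at 130 °C and then acidification lead straight to 36, and no new compound is made on the way (F0).

## Further compounds

F1 | step 8 | ethyl (2E,4E)-5-(4-methoxyphenyl)-3-methylpenta-2,4-dienoate | CCOC(=O)/C=C(C)/C=C/c1ccc(OC)cc1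
F2 | step 8 | (2E,4E)-5-(4-methoxyphenyl)-3-methylpenta-2,4-dienoic acid | OC(=O)/C=C(C)/C=C/c1ccc(OC)cc1
F3 | step 8 | (2E,4E)-5-(4-methoxyphenyl)-3-methylpenta-2,4-dienoyl chloride | ClC(=O)/C=C(C)/C=C/c1ccc(OC)cc1
F4 | step 4 | methyl (S)-1-(4-bromo-3,5-dimethoxyphenyl)prop-2-yn-1-yl carbonate | C#C[C@H](OC(=O)OC)c1cc(OC)c(Br)c(OC)c1
F5 | step 4 | 2-[(aS)-3-(4-bromo-3,5-dimethoxyphenyl)propa-1,2-dien-1-yl]-4,4,5,5-tetramethyl-1,3,2-dioxaborolane | CC1(C)OB(OC1(C)C)C([H])=[C@@]=C([H])c1cc(OC)c(Br)c(OC)c1
F6 | step 14 | {2-[(2,4-dimethoxybenzyl)oxy]-6-methoxy-4-[(2S,3S)-4-methoxy-2-(4-methoxyphenyl)-6-[(E)-2-(4-methoxyphenyl)ethenyl]-2,3-dihydrobenzofuran-3-yl]phenyl}(3,5-dimethoxyphenyl)methanethione | COc1ccc(/C=C/c2cc(OC)c3c(c2)O[C@H](c2ccc(OC)cc2)[C@H]3c2cc(OCc4ccc(OC)cc4OC)c(C(=S)c4cc(OC)cc(OC)c4)c(OC)c2)cc1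
F7 | step 15 | {2-hydroxy-6-methoxy-4-[(2S,3S)-4-methoxy-2-(4-methoxyphenyl)-6-[(E)-2-(4-methoxyphenyl)ethenyl]-2,3-dihydrobenzofuran-3-yl]phenyl}(3,5-dimethoxyphenyl)methanol (both carbinol epimers) | COc1ccc(/C=C/c2cc(OC)c3c(c2)O[C@H](c2ccc(OC)cc2)[C@H]3c2cc(O)c(C(O)c4cc(OC)cc(OC)c4)c(OC)c2)cc1
F8 | step 15 | 2-[(3,5-dimethoxyphenyl)(4-methylphenylsulfonyl)methyl]-3-methoxy-5-[(2S,3S)-4-methoxy-2-(4-methoxyphenyl)-6-[(E)-2-(4-methoxyphenyl)ethenyl]-2,3-dihydrobenzofuran-3-yl]phenol (both epimers at the sulfonyl carbon) | COc1ccc(/C=C/c2cc(OC)c3c(c2)O[C@H](c2ccc(OC)cc2)[C@H]3c2cc(O)c(C(c4cc(OC)cc(OC)c4)S(=O)(=O)c4ccc(C)cc4)c(OC)c2)cc1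
F9 | step 15 | trans-1-(2,4-dimethoxybenzyl)-2,5-dimethylthiolan-1-ium tetrafluoroborate (single enantiomer; hand of the thiolane not drawn here or in A4) | CC1CCC(C)[S+]1Cc1ccc(OC)cc1OC.F[B-](F)(F)F
F0 | step 17 | none | none
A1 | alternative 1 | (2S)-7-benzyloxy-5-methoxy-2-(4-methoxyphenyl)chroman-4-one | O=C1C[C@@H](c2ccc(OC)cc2)Oc2cc(OCc3ccccc3)cc(OC)c12
A2 | alternative 1 | methyl (2S,3S)-6-benzyloxy-4-methoxy-2-(4-methoxyphenyl)-2,3-dihydrobenzofuran-3-carboxylate | c1ccccc1COc2cc(OC)c3c(c2)O[C@H](c2ccc(OC)cc2)[C@H]3C(=O)OC
A3 | alternative 2 | 5-bromo-2-[(3,5-dimethoxyphenyl)(4-methylphenylsulfonyl)methyl]-3-methoxyphenol | Cc1ccc(cc1)S(=O)(=O)C(c1cc(OC)cc(OC)c1)c1c(O)cc(Br)cc1OC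
A4 | alternative 2 | trans-1-(2,4-dimethoxybenzyl)-2,5-dimethylthiolan-1-ium tetrafluoroborate | CC1CCC(C)[S+]1Cc1ccc(OC)cc1OC.F[B-](F)(F)F
A5 | alternative 2 | (2S,3S)-6-bromo-2-(2,4-dimethoxyphenyl)-3-(3,5-dimethoxyphenyl)-4-methoxy-2,3-dihydrobenzofuran | Brc2cc(OC)c3c(c2)O[C@H](c2ccc(OC)cc2OC)[C@H]3c2cc(OC)cc(OC)c2
A6 | alternative 3 | 1-[(2S,3S)-6-bromo-4-methoxy-2-(4-methoxyphenyl)-2,3-dihydrobenzofuran-3-yl]hexane-1,3,5-trione | Brc2cc(OC)c3c(c2)O[C@H](c2ccc(OC)cc2)[C@H]3C(=O)CC(=O)CC(=O)C
A7 | alternative 3 | 5-[(2S,3S)-6-bromo-4-methoxy-2-(4-methoxyphenyl)-2,3-dihydrobenzofuran-3-yl]benzene-1,3-diol | Brc2cc(OC)c3c(c2)O[C@H](c2ccc(OC)cc2)[C@H]3c2cc(O)cc(O)c2
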